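**Retrosynthetic overview**
- The veratrate is put on last, by selective acylation of the secondary C6–OH of jaeschkeanadiol. That carbinol comes from a C4–OH-directed reduction of the trans-hydroazulen-6-one.
- The seven-membered ring is closed last. Rhodium hydroacylation of a cyclopentane-bound 4,6-dienal forms C6–C7 and moves the alkene to C8=C9.
- The cyclopentane and a β-lactone form together in one catalytic asymmetric aldol-lactonisation of an acyclic racemic keto acid. This step fixes C4 and C5 and sorts out C1.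
- The keto acid comes from isobutyraldehyde, methyl vinyl ketone, Meldrum's acid and 2-methylbut-1-en-3-yne.
- Daucane labels: C1 quaternary carbon, C4 carbinol bearing isopropyl, C5 ring-fusion CH, C6 ester carbon, C8=C9 alkene.

Assumption: the sense of induction of the isothiourea catalyst in step 5 is taken as drawn. Its antipode is equally available if the opposite sense is found.

**Step 1**
Reactants: 1 2-methylpropanal (isobutyraldehyde); 2 but-3-en-2-one (methyl vinyl ketone)
Product: 3 6-methylheptane-2,5-dione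
Conditions: 3-benzyl-5-(2-hydroxyethyl)-4-methylthiazolium chloride (10 mol%), Et3N, EtOH, 78 °C
Reagents that add atoms: none
Why: In this Stetter reaction the thiazolylidene turns the aldehyde into an acyl-anion equivalent that adds 1,4 to the enone, giving C1–C4 with both ketones and no stereocentre.

**Step 2**
Reactants: 3 6-methylheptane-2,5-dione; 4 Meldrum's acid (2,2-dimethyl-1,3-dioxane-4,6-dione)
Product: 5 2,2-dimethyl-5-(6-methyl-5-oxoheptan-2-ylidene)-1,3-dioxane-4,6-dione
Conditions: TiCl4, pyridine, THF–CH2Cl2, 0 to 23 °C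
Reagents that add atoms: none
Why: This titanium-mediated Knoevenagel condensation takes place at the unhindered methyl ketone rather than the isopropyl ketone, and the symmetric acceptor has no alkene geometry to control.

**Step 3**
Reactants: 6 2-methylbut-1-en-3-yne; 5 2,2-dimethyl-5-(6-methyl-5-oxoheptan-2-ylidene)-1,3-dioxane-4,6-dione
Product: 8 rac-2,2-dimethyl-5-[(7E)-2,6,9-trimethyl-3-oxodeca-7,9-dien-6-yl]-1,3-dioxane-4,6-dione, via dienylzirconocene chloride 7 (not isolated)
Conditions: Cp2ZrHCl, THF, 23 °C; then 5, CuBr·SMe2 (10 mol%), 40 °C; then 1 M HCl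
Reagents that add atoms: none
Why: Syn-hydrozirconation of the alkyne gives the E-dienyl metal, whose copper-catalysed conjugate addition to the doubly activated alkene builds quaternary C1 as a racemate while the organozirconium leaves the ketone untouched.

**Step 4**
Reactants: 8 rac-2,2-dimethyl-5-[(7E)-2,6,9-trimethyl-3-oxodeca-7,9-dien-6-yl]-1,3-dioxane-4,6-dione
Product: 9 rac-(4E)-3,6-dimethyl-3-(4-methyl-3-oxopentyl)hepta-4,6-dienoic acid
Conditions: pyridine–H2O 10:1, 95 °C
Reagents that add atoms: water, O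
Why: Hydrolytic opening of the Meldrum's acid ring followed by decarboxylation of the malonic half-acid leaves the C5–C6 acetic acid arm and does not touch C1.

**Step 5**
Reactants: 9 rac-(4E)-3,6-dimethyl-3-(4-methyl-3-oxopentyl)hepta-4,6-dienoic acid
Product: 11 (1R,2R,5R)-2-methyl-2-[(1E)-3-methylbuta-1,3-dien-1-yl]-5-(propan-2-yl)-6-oxabicyclo[3.2.0]heptan-7-one, via tosyl mixed anhydride 10 (not isolated)
Conditions: TsCl, iPr2NEt, LiCl, (R)-2-phenyl-3,4-dihydro-2H-benzo[4,5]thiazolo[3,2-a]pyrimidine (20 mol%), CH2Cl2, 23 °C, slow addition of 9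
Reagents that add atoms: none
Why: Proposed new method: the nucleophile-catalysed aldol-lactonisation known for simple keto acids is run here on a racemic acid, where tosyl activation and acyl transfer give a chiral acylammonium whose ammonium enolate (C5) adds to the isopropyl ketone (C4) from the open face and the tertiary alkoxide closes the oxetanone irreversibly, so cyclopentane and β-lactone form together with O4 and C6 necessarily cis and C4/C5 fixed by the catalyst, and because methyl and dienyl at C1 differ little in size both enantiomers of 9 react alike, the (S)-acid giving 11 and the (R)-acid its C1 epimer that is removed by chromatography (at most half of the material), the closest known types being the catalytic asymmetric bis-cyclisation of keto acids and stereodivergent reactions on racemic mixtures.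

**Step 6**
Reactants: 11 (1R,2R,5R)-2-methyl-2-[(1E)-3-methylbuta-1,3-dien-1-yl]-5-(propan-2-yl)-6-oxabicyclo[3.2.0]heptan-7-one
Product: 12 (1R,2R,5R)-2-hydroxy-5-methyl-5-[(1E)-3-methylbuta-1,3-dien-1-yl]-2-(propan-2-yl)cyclopentane-1-carbaldehyde
Conditions: iBu2AlH (1.1 equiv), CH2Cl2, −78 °C; then aq. potassium sodium tartrate
Reagents that add atoms: none
Why: Partial hydride reduction of the strained lactone stops at the aluminium hemiacetal and releases the β-hydroxy aldehyde on work-up, and C5 is safe because formyl trans to isopropyl is already the more stable epimer.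

**Step 7**
Reactants: 12 (1R,2R,5R)-2-hydroxy-5-methyl-5-[(1E)-3-methylbuta-1,3-dien-1-yl]-2-(propan-2-yl)cyclopentane-1-carbaldehyde
Product: 13 (3R,3aR,8aR)-3-hydroxy-6,8a-dimethyl-3-(propan-2-yl)-2,3,3a,5,8,8a-hexahydroazulen-4(1H)-one
Conditions: [Rh(nbd)(dppe)]BF4 (10 mol%, pre-treated with H2), ClCH2CH2Cl, 65 °C
Reagents that add atoms: none
Why: In this intramolecular hydroacylation of a 4,6-dienal with cationic monovalent rhodium the acyl hydride delivers H to C10, and since closure of the six-membered rhodacycle to a trans-fused bicyclo[3.3.0]octanone is too strained, the allyl-rhodium slips and bonds C6 to C7, giving the β,γ-unsaturated cycloheptenone with the C8=C9 alkene and no change at C1, C4 or C5.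

**Step 8**
Reactants: 13 (3R,3aR,8aR)-3-hydroxy-6,8a-dimethyl-3-(propan-2-yl)-2,3,3a,5,8,8a-hexahydroazulen-4(1H)-one
Product: 14 (3R,3aS,4S,8aR)-6,8a-dimethyl-3-(propan-2-yl)-1,2,3,3a,4,5,8,8a-octahydroazulene-3,4-diol (jaeschkeanadiol)
Conditions: Me4NBH(OAc)3, MeCN–AcOH 1:1, −30 °C
Reagents that add atoms: none
Why: In this hydroxyl-directed Evans–Saksena reduction the boron binds to the β-face C4–OH and passes hydride to the β face of C6=O, which sets the 6α-carbinol (anti 1,3-diol), and the low temperature keeps the β,γ-alkene out of conjugation.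

**Step 9**
Reactants: 14 jaeschkeanadiol; 15 3,4-dimethoxybenzoyl chloride (veratroyl chloride)
Product: 16 (3R,3aS,4S,8aR)-3-hydroxy-6,8a-dimethyl-3-(propan-2-yl)-1,2,3,3a,4,5,8,8a-octahydroazulen-4-yl 3,4-dimethoxybenzoate (target)
Conditions: 15 (1.3 equiv), Et3N, DMAP (20 mol%), CH2Cl2, 0 to 23 °C
Reagents that add atoms: none
Why: DMAP-catalysed acylation takes only the secondary C6–OH because the tertiary C4–OH next to the isopropyl group is too hindered, and no stereocentre is touched.

**Compound list**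

| No. | Name | SMILES | Role |
|---|---|---|---|
| 1 | 2-methylpropanal | CC(C)C=O | starting material |
| 2 | but-3-en-2-one | C=CC(C)=O | starting material |
| 3 | 6-methylheptane-2,5-dione | CC(C)C(=O)CCC(C)=O | intermediate |
| 4 | Meldrum's acid | CC1(C)OC(=O)CC(=O)O1 | starting material |
| 5 | 2,2-dimethyl-5-(6-methyl-5-oxoheptan-2-ylidene)-1,3-dioxane-4,6-dione | CC(C)C(=O)CCC(C)=C1C(=O)OC(C)(C)OC1=O | intermediate |
| 6 | 2-methylbut-1-en-3-yne | C=C(C)C#C | starting material |
| 7 | chlorobis(cyclopentadienyl)[(1E)-3-methylbuta-1,3-dien-1-yl]zirconium | C=C(C)/C=C/[Zr](Cl)(C1C=CC=C1)C1C=CC=C1 | intermediate |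
| 8 | rac-2,2-dimethyl-5-[(7E)-2,6,9-trimethyl-3-oxodeca-7,9-dien-6-yl]-1,3-dioxane-4,6-dione | CC(C)C(=O)CCC(C)(/C=C/C(C)=C)C1C(=O)OC(C)(C)OC1=O | intermediate |
| 9 | rac-(4E)-3,6-dimethyl-3-(4-methyl-3-oxopentyl)hepta-4,6-dienoic acid | OC(=O)CC(C)(CCC(=O)C(C)C)/C=C/C(C)=C | intermediate |
| 10 | mixed anhydride of 9 and 4-methylbenzenesulfonic acid | Cc1ccc(cc1)S(=O)(=O)OC(=O)CC(C)(CCC(=O)C(C)C)/C=C/C(C)=C | intermediate |
| 11 | (1R,2R,5R)-2-methyl-2-[(1E)-3-methylbuta-1,3-dien-1-yl]-5-(propan-2-yl)-6-oxabicyclo[3.2.0]heptan-7-one | O=C1O[C@@]2(C(C)C)CC[C@](C)(/C=C/C(C)=C)[C@@H]12 | intermediate |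
| 12 | (1R,2R,5R)-2-hydroxy-5-methyl-5-[(1E)-3-methylbuta-1,3-dien-1-yl]-2-(propan-2-yl)cyclopentane-1-carbaldehyde | O=C[C@H]1[C@](O)(C(C)C)CC[C@]1(C)/C=C/C(C)=C | intermediate |
| 13 | (3R,3aR,8aR)-3-hydroxy-6,8a-dimethyl-3-(propan-2-yl)-2,3,3a,5,8,8a-hexahydroazulen-4(1H)-one | O=C1CC(C)=CC[C@@]2(C)CC[C@@](O)(C(C)C)[C@H]12 | intermediate |
| 14 | jaeschkeanadiol | O[C@H]1CC(C)=CC[C@@]2(C)CC[C@@](O)(C(C)C)[C@H]12 | intermediate |
| 15 | 3,4-dimethoxybenzoyl chloride | COc1ccc(C(=O)Cl)cc1OC | starting material |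
| 16 | jaeschkeanadiol veratrate | COc1ccc(C(=O)O[C@H]2CC(C)=CC[C@@]3(C)CC[C@@](O)(C(C)C)[C@H]23)cc1OC | target |

**Step count and longest linear sequence**
- Total step count: 9.
- Longest linear sequence: 9 (1 and 2 to 16).

**Steps most likely to fail**

Step 5 (aldol-lactonisation on a hindered isopropyl ketone, with the catalyst having to override the substrate). The fallback sets out from 9 and comes back at 12.
- Activate the acid with pivaloyl chloride and Et3N and couple it to lithiated 4-benzyl-1,3-oxazolidin-2-one of the hand appropriate for the (1R,2R,5R) aldol. This gives 4-benzyl-3-[(3S,4E)-3,6-dimethyl-3-(4-methyl-3-oxopentyl)hepta-4,6-dienoyl]-1,3-oxazolidin-2-one F3 together with its C3 epimer.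
- Soft enolisation with TiCl4 and iPr2NEt at −78 °C then drives an auxiliary-controlled intramolecular titanium aldol. The product is 4-benzyl-3-{[(1R,2R,5R)-2-hydroxy-5-methyl-5-[(1E)-3-methylbuta-1,3-dien-1-yl]-2-(propan-2-yl)cyclopentyl]carbonyl}-1,3-oxazolidin-2-one F4, which is separated from the aldol of the epimer.
- LiBH4 cleaves the imide to (1R,2S,3R)-2-(hydroxymethyl)-3-methyl-3-[(1E)-3-methylbuta-1,3-dien-1-yl]-1-(propan-2-yl)cyclopentan-1-ol F5.
- Dess–Martin periodinane oxidises only the primary alcohol, giving 12.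

Step 7 (decarbonylation, cyclopentanone formation or retro-aldol may compete with seven-ring closure). The fallback sets out from 11 and comes back at 13, replacing the organometallic closure by a radical one.
- Me2AlSePh opens the lactone to Se-phenyl (1R,2R,5R)-2-hydroxy-5-methyl-5-[(1E)-3-methylbuta-1,3-dien-1-yl]-2-(propan-2-yl)cyclopentane-1-carboselenoate F6.
- Slow addition of Bu3SnH with AIBN in benzene at 80 °C generates the acyl radical. It attacks the diene terminus C7 in the 7-endo mode.
- The resulting allyl radical takes up hydrogen at C10 to give 13.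

Step 3 (transfer of a dienyl group to a tetrasubstituted acceptor). The fallback sets out from 5 and comes back at 9, building the diene in two stages.
- Add CH2=CHMgBr with CuBr·SMe2 and Me3SiCl in THF at −78 °C. This gives rac-2,2-dimethyl-5-(3,7-dimethyl-6-oxooct-1-en-3-yl)-1,3-dioxane-4,6-dione F1.
- Wet pyridine at 95 °C gives rac-3-ethenyl-3,7-dimethyl-6-oxooctanoic acid F2.
- A Heck reaction with 2-bromopropene (Pd(OAc)2, P(o-tol)3, Et3N, MeCN, 80 °C) extends the vinyl group to the E-diene of 9.

**Further compounds**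
F1 | step 3 | rac-2,2-dimethyl-5-(3,7-dimethyl-6-oxooct-1-en-3-yl)-1,3-dioxane-4,6-dione | CC(C)C(=O)CCC(C)(C=C)C1C(=O)OC(C)(C)OC1=O
F2 | step 3 | rac-3-ethenyl-3,7-dimethyl-6-oxooctanoic acid | OC(=O)CC(C)(C=C)CCC(=O)C(C)C
F3 | step 5 | 4-benzyl-3-[(3S,4E)-3,6-dimethyl-3-(4-methyl-3-oxopentyl)hepta-4,6-dienoyl]-1,3-oxazolidin-2-one (auxiliary stereochemistry not shown here or in F4) | O=C(C[C@](C)(CCC(=O)C(C)C)/C=C/C(C)=C)N1C(Cc2ccccc2)COC1=O
F4 | step 5 | 4-benzyl-3-{[(1R,2R,5R)-2-hydroxy-5-methyl-5-[(1E)-3-methylbuta-1,3-dien-1-yl]-2-(propan-2-yl)cyclopentyl]carbonyl}-1,3-oxazolidin-2-one | O=C([C@H]1[C@](O)(C(C)C)CC[C@]1(C)/C=C/C(C)=C)N1C(Cc2ccccc2)COC1=O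
F5 | step 5 | (1R,2S,3R)-2-(hydroxymethyl)-3-methyl-3-[(1E)-3-methylbuta-1,3-dien-1-yl]-1-(propan-2-yl)cyclopentan-1-ol | OC[C@H]1[C@](O)(C(C)C)CC[C@]1(C)/C=C/C(C)=C
F6 | step 7 | Se-phenyl (1R,2R,5R)-2-hydroxy-5-methyl-5-[(1E)-3-methylbuta-1,3-dien-1-yl]-2-(propan-2-yl)cyclopentane-1-carboselenoate | O=C([Se]c1ccccc1)[C@H]1[C@](O)(C(C)C)CC[C@]1(C)/C=C/C(C)=C
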